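**Plan**

- Retrosynthesis: the O7–allyl bond is cut last. Ring C is cut at O1–C2 and at C3–OH, which leads back to 2'-hydroxychalcone 19. Its Cα=Cβ bond is cut into ring A ketone 5 and ring B aldehyde 17. In 17 the aryl–CH2 bond (aryl Grignard plus glycidate) and the isopropenyl C=C (tertiary carbinol) are cut, and in 5 the C5'–O bond.
- Forward: ring A ketone (steps 1–3) and ring B aldehyde with its side chain (steps 4–9) are joined by Claisen–Schmidt condensation (step 10). Ring C, the only ring made, closes in step 11, and deallylation (step 12) ends the route.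
- Enabling feature: C2–C3–C4 of ring C, with O1 on C2 and a hydroxyl on C3, is the enone of a 2'-hydroxychalcone raised by one oxidation level. The methoxy group on C4' of ring B, para to C1', makes C2 the carbon that best carries positive charge, so the ring A phenoxide oxygen closes there.
- Stereochemistry: the single centre (C2'' of the side chain, R) comes from methyl (R)-glycidate. Its C–O bond is never broken and no later step enolises or ionises it.

Key step: step 11

Remark on the chemistry: compounds 18, 20 and 21 form as mixtures of two diastereomers (new centres unselective beside the fixed (R) centre). Their SMILES leave the new centres open, and all converge on single compounds.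

**Route**

Step 1
Reactants: 1 2',4'-dihydroxy-6'-methoxyacetophenone
Product: 2 4'-allyloxy-2'-hydroxy-6'-methoxyacetophenone
Conditions: allyl bromide (1.05 equiv), K2CO3 (1.2 equiv), acetone, reflux
Reagents that add atoms: allyl bromide, C=CCBr
Why: Williamson ether synthesis under weak base; the 2'-hydroxyl is held in a hydrogen bond to the acetyl carbonyl and is less acidic and less nucleophilic, so one equivalent of allyl bromide should alkylate only the free 4'-hydroxyl.

Step 2
Reactants: 2 4'-allyloxy-2'-hydroxy-6'-methoxyacetophenone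
Product: 4 4'-allyloxy-2',5'-dihydroxy-6'-methoxyacetophenone, via potassium aryl sulfate 3 (not isolated)
Conditions: K2S2O8 (1.1 equiv), 10% aq. NaOH/pyridine, 0 °C to rt; HCl to pH 4 and extraction of unreacted 2; then conc. HCl, Na2SO3, 85 °C
Reagents that add atoms: potassium peroxodisulfate, [K+].[K+].[O-]S(=O)(=O)OOS(=O)(=O)[O-]
Why: Elbs persulfate oxidation; the phenoxide of 2 attacks a peroxide oxygen through its free para carbon C5' (the reaction is para-selective), and aryl sulfate 3 is then hydrolysed at the S–O bond by hot dilute acid, conditions an allyl aryl ether should tolerate.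

Step 3
Reactants: 4 4'-allyloxy-2',5'-dihydroxy-6'-methoxyacetophenone
Product: 5 4'-allyloxy-2'-hydroxy-5',6'-dimethoxyacetophenone
Conditions: Me2SO4 (1.05 equiv), K2CO3 (1.1 equiv), acetone, N2, 40 °C
Reagents that add atoms: dimethyl sulfate, COS(=O)(=O)OC
Why: Selective Williamson O-methylation; only the new C5' hydroxyl is free of the hydrogen bond to the carbonyl, so one equivalent of dimethyl sulfate should methylate it and leave the chelated 2'-hydroxyl, the usual selectivity of quinacetophenones.

Step 4
Reactants: 6 3-bromo-4-methoxybenzaldehyde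
Product: 7 2-(3-bromo-4-methoxyphenyl)-1,3-dioxolane
Conditions: ethylene glycol (3 equiv), p-TsOH·H2O (2 mol%), toluene, reflux, Dean–Stark trap
Reagents that add atoms: ethylene glycol, OCCO
Why: Acid-catalysed acetalisation with azeotropic removal of water masks the aldehyde as a dioxolane that is inert to magnesium and to Grignard reagents.

Step 5
Reactants: 7 2-(3-bromo-4-methoxyphenyl)-1,3-dioxolane; 8 methyl (R)-glycidate
Product: 10 methyl (2R)-3-[5-(1,3-dioxolan-2-yl)-2-methoxyphenyl]-2-hydroxypropanoate, via arylmagnesium bromide 9 (not isolated)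
Conditions: Mg turnings, 1,2-dibromoethane (cat.), THF, 50 °C; then added to 8 (0.8 equiv) and CuI (10 mol%), THF, −40 to −20 °C; aq. NH4Cl
Reagents that add atoms: none
Why: Magnesium insertion gives Grignard reagent 9, and copper-catalysed Grignard opening of the terminal epoxide proceeds by SN2 attack at the unsubstituted C3 faster than addition to the ester at −40 °C; the C2–O bond is not touched, so the (R) centre of 8 is carried over as (2R).

Step 6
Reactants: 10 methyl (2R)-3-[5-(1,3-dioxolan-2-yl)-2-methoxyphenyl]-2-hydroxypropanoate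
Product: 11 methyl (2R)-3-[5-(1,3-dioxolan-2-yl)-2-methoxyphenyl]-2-(triethylsilyloxy)propanoate
Conditions: Et3SiCl (1.2 equiv), imidazole (2 equiv), CH2Cl2, 0 °C to rt
Reagents that add atoms: chlorotriethylsilane, CC[Si](Cl)(CC)CC
Why: Standard silylation of a secondary alcohol; the triethylsilyl ether blocks the hydroxyl during Grignard addition and dehydration and is labile enough to leave together with the acetal in step 9.

Step 7
Reactants: 11 methyl (2R)-3-[5-(1,3-dioxolan-2-yl)-2-methoxyphenyl]-2-(triethylsilyloxy)propanoate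
Product: 13 (3R)-4-[5-(1,3-dioxolan-2-yl)-2-methoxyphenyl]-2-methyl-3-(triethylsilyloxy)butan-2-ol, via methyl ketone 12 (not isolated)
Conditions: MeMgBr (3 equiv), THF, 0 °C to rt; aq. NH4Cl
Reagents that add atoms: methylmagnesium bromide, C[Mg]Br
Why: Double Grignard addition to an ester; methyl ketone 12 is more electrophilic than the ester and is consumed as it forms, and addition outruns enolisation, so the α-silyloxy centre should stay (R).

Step 8
Reactants: 13 (3R)-4-[5-(1,3-dioxolan-2-yl)-2-methoxyphenyl]-2-methyl-3-(triethylsilyloxy)butan-2-ol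
Product: 15 2-{4-methoxy-3-[(2R)-3-methyl-2-(triethylsilyloxy)but-3-en-1-yl]phenyl}-1,3-dioxolane, via sulfamate ester 14 (not isolated)
Conditions: Burgess reagent (methyl N-(triethylammoniosulfonyl)carbamate, 2 equiv), toluene, 50 °C
Reagents that add atoms: none
Why: Burgess dehydration; the tertiary alcohol forms sulfamate ester 14, which undergoes intramolecular syn elimination toward a methyl hydrogen, because the only other β-hydrogen sits on the hindered silyloxy carbon and would lead to a silyl enol ether; this is the established way to turn a 2-hydroxyprop-2-yl group next to an oxygenated carbon into an isopropenyl group, and the stereocentre is not involved.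

Step 9
Reactants: 15 2-{4-methoxy-3-[(2R)-3-methyl-2-(triethylsilyloxy)but-3-en-1-yl]phenyl}-1,3-dioxolane
Product: 17 3-[(2R)-2-hydroxy-3-methylbut-3-en-1-yl]-4-methoxybenzaldehyde, via silyl ether aldehyde 16 (not isolated)
Conditions: 1 M aq. HCl, THF, 0 °C to rt
Reagents that add atoms: water, O
Why: Dilute aqueous acid should hydrolyse the electron-rich aryl dioxolane first (aldehyde 16) and then the triethylsilyl ether, under conditions too mild to ionise the secondary allylic alcohol or to hydrate the 1,1-disubstituted alkene.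

Step 10
Reactants: 5 4'-allyloxy-2'-hydroxy-5',6'-dimethoxyacetophenone; 17 3-[(2R)-2-hydroxy-3-methylbut-3-en-1-yl]-4-methoxybenzaldehyde
Product: 19 (E)-1-[4-(allyloxy)-2-hydroxy-5,6-dimethoxyphenyl]-3-{3-[(2R)-2-hydroxy-3-methylbut-3-en-1-yl]-4-methoxyphenyl}prop-2-en-1-one, via aldol adduct 18 (not isolated)
Conditions: KOH (50% aq., 10 equiv), EtOH, rt; then 1 M HCl to pH 5
Reagents that add atoms: none
Why: Claisen–Schmidt condensation; the enolate of ketone 5 adds to the non-enolisable aldehyde 17 and aldol 18 loses water by E1cB to the (E)-enone, while the allyl ether, the isopropenyl group and the base-stable secondary alcohol are spectators.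

Step 11
Reactants: 19 (E)-1-[4-(allyloxy)-2-hydroxy-5,6-dimethoxyphenyl]-3-{3-[(2R)-2-hydroxy-3-methylbut-3-en-1-yl]-4-methoxyphenyl}prop-2-en-1-one
Product: 22 7-(allyloxy)-3-hydroxy-2-{3-[(2R)-2-hydroxy-3-methylbut-3-en-1-yl]-4-methoxyphenyl}-5,6-dimethoxy-4H-chromen-4-one, via chalcone epoxide 20 (not isolated), via dihydroflavonol 21 (not isolated)
Conditions: 30% aq. H2O2 (5 equiv), 2 M aq. NaOH (5 equiv), MeOH, 0 °C then rt; then 1 M HCl to pH 5
Reagents that add atoms: hydrogen peroxide, OO
Why: Hydroperoxide anion adds to the β-carbon of the enone and the enolate closes the oxirane (Weitz–Scheffer epoxidation) to give 20, the ring A phenoxide opens the oxirane at the benzylic carbon to form O1–C2 and leave the oxygen on C3 (21), and base with more peroxide dehydrogenates C2–C3 to the flavonol; direct conjugate addition of the phenoxide with capture of the enolate by H2O2 would give the same 21. The closest known reaction type is the Algar–Flynn–Oyamada conversion of 2'-hydroxychalcones into flavonols with alkaline H2O2. Ring C closes by 6-endo-tet opening of the epoxide by O1. The two centres made at C2 and C3 are transient and vanish on dehydrogenation, so no element of control is needed, and the remote side-chain centre stays (R). The step needs attack at C2 and not at C3 (5-exo, leading to an aurone); the ring B methoxy group para to the benzylic carbon should secure this by stabilising positive charge at C2, helped by the low temperature, against the twist imposed by the ring A methoxy group ortho to the ketone. Chemoselectivity rests on the nucleophilic oxidant, which attacks only the electron-poor enone and should leave the isopropenyl and allyl alkenes and the free alcohol alone.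

Step 12
Reactants: 22 7-(allyloxy)-3-hydroxy-2-{3-[(2R)-2-hydroxy-3-methylbut-3-en-1-yl]-4-methoxyphenyl}-5,6-dimethoxy-4H-chromen-4-one
Product: 23 3,7-dihydroxy-2-{3-[(2R)-2-hydroxy-3-methylbut-3-en-1-yl]-4-methoxyphenyl}-5,6-dimethoxy-4H-chromen-4-one
Conditions: Pd(PPh3)4 (5 mol%), morpholine (5 equiv), degassed THF, rt
Reagents that add atoms: none
Why: Tsuji–Trost deallylation; zerovalent palladium ionises the allyl aryl ether to a π-allyl complex with the 7-phenoxide as leaving group and morpholine takes up the allyl group, whereas the free secondary allylic alcohol is too poor a leaving group to ionise and the isopropenyl alkene is inert, so these neutral conditions should give 23 with the (R) centre untouched.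

**Compound list**

1 | 2',4'-dihydroxy-6'-methoxyacetophenone | CC(=O)c1c(O)cc(O)cc1OC | starting material
2 | 4'-allyloxy-2'-hydroxy-6'-methoxyacetophenone | CC(=O)c1c(O)cc(OCC=C)cc1OC | intermediate
3 | potassium 3-acetyl-6-(allyloxy)-4-hydroxy-2-methoxyphenyl sulfate (not isolated) | CC(=O)c1c(O)cc(OCC=C)c(OS(=O)(=O)[O-])c1OC.[K+] | intermediate
4 | 4'-allyloxy-2',5'-dihydroxy-6'-methoxyacetophenone | CC(=O)c1c(O)cc(OCC=C)c(O)c1OC | intermediate
5 | 4'-allyloxy-2'-hydroxy-5',6'-dimethoxyacetophenone | CC(=O)c1c(O)cc(OCC=C)c(OC)c1OC | intermediate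
6 | 3-bromo-4-methoxybenzaldehyde | COc1ccc(C=O)cc1Br | starting material
7 | 2-(3-bromo-4-methoxyphenyl)-1,3-dioxolane | COc1ccc(C2OCCO2)cc1Br | intermediate
8 | methyl (R)-glycidate, methyl (2R)-oxirane-2-carboxylate | COC(=O)[C@H]1CO1 | starting material
9 | [5-(1,3-dioxolan-2-yl)-2-methoxyphenyl]magnesium bromide (not isolated) | COc1ccc(C2OCCO2)cc1[Mg]Br | intermediate
10 | methyl (2R)-3-[5-(1,3-dioxolan-2-yl)-2-methoxyphenyl]-2-hydroxypropanoate | COC(=O)[C@H](O)Cc1cc(C2OCCO2)ccc1OC | intermediate
11 | methyl (2R)-3-[5-(1,3-dioxolan-2-yl)-2-methoxyphenyl]-2-(triethylsilyloxy)propanoate | COC(=O)[C@H](O[Si](CC)(CC)CC)Cc1cc(C2OCCO2)ccc1OC | intermediate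
12 | (3R)-4-[5-(1,3-dioxolan-2-yl)-2-methoxyphenyl]-3-(triethylsilyloxy)butan-2-one (not isolated in step 7) | CC(=O)[C@H](O[Si](CC)(CC)CC)Cc1cc(C2OCCO2)ccc1OC | intermediate
13 | (3R)-4-[5-(1,3-dioxolan-2-yl)-2-methoxyphenyl]-2-methyl-3-(triethylsilyloxy)butan-2-ol | CC(C)(O)[C@H](O[Si](CC)(CC)CC)Cc1cc(C2OCCO2)ccc1OC | intermediate
14 | triethylammonium salt of the N-(methoxycarbonyl)sulfamate ester of the tertiary hydroxyl of 13, (R) centre unchanged (not isolated) | COC(=O)[N-]S(=O)(=O)OC(C)(C)[C@H](O[Si](CC)(CC)CC)Cc1cc(C2OCCO2)ccc1OC.CC[NH+](CC)CC | intermediate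
15 | 2-{4-methoxy-3-[(2R)-3-methyl-2-(triethylsilyloxy)but-3-en-1-yl]phenyl}-1,3-dioxolane | C=C(C)[C@H](O[Si](CC)(CC)CC)Cc1cc(C2OCCO2)ccc1OC | intermediate
16 | 4-methoxy-3-[(2R)-3-methyl-2-(triethylsilyloxy)but-3-en-1-yl]benzaldehyde (not isolated) | C=C(C)[C@H](O[Si](CC)(CC)CC)Cc1cc(C=O)ccc1OC | intermediate
17 | 3-[(2R)-2-hydroxy-3-methylbut-3-en-1-yl]-4-methoxybenzaldehyde | C=C(C)[C@H](O)Cc1cc(C=O)ccc1OC | intermediate
18 | 1-[4-(allyloxy)-2-hydroxy-5,6-dimethoxyphenyl]-3-hydroxy-3-{3-[(2R)-2-hydroxy-3-methylbut-3-en-1-yl]-4-methoxyphenyl}propan-1-one, both C3 epimers (not isolated) | C=C(C)[C@H](O)Cc1cc(C(O)CC(=O)c2c(O)cc(OCC=C)c(OC)c2OC)ccc1OC | intermediate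
19 | (E)-1-[4-(allyloxy)-2-hydroxy-5,6-dimethoxyphenyl]-3-{3-[(2R)-2-hydroxy-3-methylbut-3-en-1-yl]-4-methoxyphenyl}prop-2-en-1-one | C=C(C)[C@H](O)Cc1cc(/C=C/C(=O)c2c(O)cc(OCC=C)c(OC)c2OC)ccc1OC | intermediate
20 | [4-(allyloxy)-2-hydroxy-5,6-dimethoxyphenyl]{trans-3-[3-((2R)-2-hydroxy-3-methylbut-3-en-1-yl)-4-methoxyphenyl]oxiran-2-yl}methanone, both trans diastereomers (not isolated) | C=C(C)[C@H](O)Cc1cc(C2OC2C(=O)c3c(O)cc(OCC=C)c(OC)c3OC)ccc1OC | intermediate
21 | 2,3-trans-7-(allyloxy)-3-hydroxy-2-{3-[(2R)-2-hydroxy-3-methylbut-3-en-1-yl]-4-methoxyphenyl}-5,6-dimethoxychroman-4-one, both trans diastereomers (not isolated) | C=C(C)[C@H](O)Cc1cc(C2Oc3cc(OCC=C)c(OC)c(OC)c3C(=O)C2O)ccc1OC | intermediate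
22 | 7-(allyloxy)-3-hydroxy-2-{3-[(2R)-2-hydroxy-3-methylbut-3-en-1-yl]-4-methoxyphenyl}-5,6-dimethoxy-4H-chromen-4-one | C=C(C)[C@H](O)Cc1cc(-c2oc3cc(OCC=C)c(OC)c(OC)c3c(=O)c2O)ccc1OC | intermediate
23 | 3,7-dihydroxy-2-{3-[(2R)-2-hydroxy-3-methylbut-3-en-1-yl]-4-methoxyphenyl}-5,6-dimethoxy-4H-chromen-4-one (CNP0264719.1) | C=C(C)[C@H](O)Cc1cc(-c2oc3cc(O)c(OC)c(OC)c3c(=O)c2O)ccc1OC | target

**Step count**

Total: 12 steps. Longest linear sequence: 9 steps (6 to 23 through steps 4–12); the ring A branch (steps 1–3) joins at step 10.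

**Steps most likely to fail**

Step 11. The ring closure may follow the five-membered mode, with the phenoxide attacking C3 of the epoxide and water then being lost to give an aurone. The methoxy group ortho to the ketone favours this by twisting the aryl ketone out of plane. Dehydrogenation of the dihydroflavonol may also stall. The fallback separates the oxidation from the ring closure and closes the ring under acid, where the benzylic carbon is the reactive one. It sets out from ketone 5, whose chelated phenol would be capped (NaH, MeOCH2Cl, DMF, 0 °C) to give 4'-allyloxy-5',6'-dimethoxy-2'-(methoxymethoxy)acetophenone F1. Claisen–Schmidt condensation of this ether with aldehyde 17 (KOH, EtOH, rt) should give the 2'-O-methoxymethyl chalcone F2. Weitz–Scheffer epoxidation (H2O2, NaOH, MeOH, rt) can then only stop at the isolable trans-epoxide F3, since no phenoxide is present. Dilute HCl in MeOH/THF (rt to 40 °C) would remove the aryl acetal and let the free phenol open the protonated epoxide at the carbon that is benzylic and para to the methoxy group. This gives dihydroflavonol 21, where the route is rejoined; 21 is then dehydrogenated to 22 by the alkaline peroxide of step 11 at 0 °C.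

Step 2. Conversion in the persulfate substitution may be low, and sulfate radicals may attack the allyl group or over-oxidise the electron-rich phenol to polymeric material. The fallback is a Teuber oxidation followed by reduction. Setting out from 2, ON(SO3K)2 (potassium nitrosodisulfonate, 2.2 equiv) in aqueous acetone buffered with KH2PO4 should oxidise the phenol, whose para position is free, to 2-acetyl-5-(allyloxy)-3-methoxy-1,4-benzoquinone F4. Aqueous Na2S2O4 in a two-phase mixture with ethyl acetate would reduce this quinone to hydroquinone 4, where the route is rejoined.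

Step 8. The sulfamate may ionise to the tertiary cation, followed by hydride shift from the silyloxy carbon (a ketone after loss of silicon). Elimination toward the silyloxy carbon or loss of the silyl group are also possible. The fallback makes the isopropenyl C=C by olefination instead of elimination. Setting out from ester 11, MeNHOMe·HCl and i-PrMgCl (THF, −20 °C) should give the N-methoxy-N-methylamide (Weinreb amide) F5. MeMgBr (THF, 0 °C) then stops at methyl ketone 12, here isolated. Salt-free Ph3P=CH2 (from Ph3PCH3Br and KN(SiMe3)2, THF, −78 to 0 °C) should methylenate 12 to 15, where the route is rejoined. The low temperature and the non-nucleophilic base guard the α-silyloxy centre against epimerisation.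

**Further compounds**

F1 | step 11 | 4'-allyloxy-5',6'-dimethoxy-2'-(methoxymethoxy)acetophenone | CC(=O)c1c(OCOC)cc(OCC=C)c(OC)c1OC
F2 | step 11 | (E)-1-[4-(allyloxy)-5,6-dimethoxy-2-(methoxymethoxy)phenyl]-3-{3-[(2R)-2-hydroxy-3-methylbut-3-en-1-yl]-4-methoxyphenyl}prop-2-en-1-one | C=C(C)[C@H](O)Cc1cc(/C=C/C(=O)c2c(OCOC)cc(OCC=C)c(OC)c2OC)ccc1OC
F3 | step 11 | [4-(allyloxy)-5,6-dimethoxy-2-(methoxymethoxy)phenyl]{trans-3-[3-((2R)-2-hydroxy-3-methylbut-3-en-1-yl)-4-methoxyphenyl]oxiran-2-yl}methanone, both trans diastereomers | C=C(C)[C@H](O)Cc1cc(C2OC2C(=O)c3c(OCOC)cc(OCC=C)c(OC)c3OC)ccc1OC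
F4 | step 2 | 2-acetyl-5-(allyloxy)-3-methoxy-1,4-benzoquinone | CC(=O)C1=C(OC)C(=O)C(OCC=C)=CC1=O
F5 | step 8 | (2R)-3-[5-(1,3-dioxolan-2-yl)-2-methoxyphenyl]-N-methoxy-N-methyl-2-(triethylsilyloxy)propanamide | CON(C)C(=O)[C@H](O[Si](CC)(CC)CC)Cc1cc(C2OCCO2)ccc1OC
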